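The runs were computed for substances that don't exist, noise included.

| flask | first end groups | second end groups | remark | time |
|---|---|---|---|---|
| maple | 0.014 M | 0.021 M | run made earlier |  |
| alder | 0.026 M | 0.021 M | run made earlier |  |
| amber | 0.010 M | 0.0210 M |  | 1.5 min |
| ochre | 0.020 M | 0.0210 M |  | 6.0 min |

| run | time / min | links / % | first end groups / % |
|---|---|---|---|
| maple | 0.250 | 8.4 | 91.5 |
| maple | 0.417 | 13.6 | 84.6 |
| maple | 0.667 | 17.1 | 77.5 |
| maple | 1.00 | 23.3 | 69.3 |
| maple | 2.00 | 37.9 | 53.0 |
| maple | 3.00 | 45.6 | 41.8 |
| alder | 0.200 | 7.0 | 94.4 |
| alder | 0.667 | 15.9 | 75.9 |
| alder | 1.00 | 22.2 | 69.9 |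
| alder | 1.50 | 29.6 | 60.6 |
| alder | 2.50 | 35.2 | 51.3 |
| alder | 3.00 | 39.3 | 47.6 |

(scatter of a reading: 1 percentage point)

- on the list of suspects stand: first end groups <-> dormant form; first end groups + second end groups -> links + released group; second end groups -> decomposed reagent

1. which one finishes higher in amount of links, in percent of the first end groups charged ("neither" within 2 percentage points) (amber / ochre / neither)
2. amount of links at the end, in percent of the first end groups charged, amber
3. amount of links at the end, in percent of the first end groups charged, ochre

Maple and alder both lose first end groups faster than they gain links, and the shortfall fits the suspected dormant form. So set links gained against first end groups lost: the ratio of these two running totals is read without the clock, though it may drift along a run. At 3.00 min this gives 0.784 for maple and 0.750 for alder, although alder's charge is about twice maple's. Pooled, these two readings give 0.768 for the link share s, the running total of links gained per first end group lost, a cumulative selectivity read at that time.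

Now turn the question round. With s held common, links rank as losses do, so amber wins if ochre loses fewer first end groups by 6.0 min than amber does by 1.5 min. Take amber's loss from alder's reading at 1.50 min, 39.4 %; my estimate for amber is then 30.2 %. Ochre's charge lies between maple's and alder's, and at 3.00 min, half of ochre's time, those runs have lost 52.4 % and 58.2 %. Alder's extra loss alone is worth 10 percentage points of links, against a margin of 2 points.

The forecast says ochre, with 32 % for amber (29 % to 35 %), above my figure, and 54 % for ochre (49 % to 60 %), on the ground that “second end groups are near 0.0085 M and fading, adding about 11 points by 6 min”.

The flask gives ochre: 32.1 % for amber, 54.4 % for ochre.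

    first end groups ⇌ dormant form (K = 0.270, k = 0.00190 s⁻¹)
    first end groups + second end groups → links + released group (k = 0.260 M⁻¹ s⁻¹)
    second end groups → decomposed reagent (k = 0.00160 s⁻¹)

By 1.50 min amber had formed links while dormant form rose to 9.35 % and second end groups fell to 72 % of their charge. From 3.00 min to 6.00 min ochre's links rose from 42.7 % to 54.4 %, with dormant form near 10.7 % and second end groups falling to 21 % of their charge. On losses, s gives 31.8 % for amber and 49.9 % for ochre, whose share reached 0.836. Ochre's lead over amber is 22 points, against the 5 points that ochre's answer moves at second end groups 0.0185 M or 0.0238 M, with first end groups and time held.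

Amber read at 25 s has lost 15.9 %, so s gives 12.2 %; the computed links are 11.9 %.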